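**Retrosynthetic overview**
- The C8 ketone is made last by forming the C8–O bond: gold-catalysed hydration of a C7≡C8 alkyne, relayed by the neighbouring 19-octenoate, so the alkyne serves as a masked ketone.
- The 19-octenoate comes from C19–O acylation of the primary allylic OH of (3R,3′R,6′R)-7,8-didehydro-β,ε-carotene-3,19,3′-triol with (E)-oct-2-enoic acid.
- The C40 triol comes from a Wittig reaction at C11=C12 between a C25 ε-end phosphonium salt and a C15 lactol; the lactol derives from a 4-alkynylbutenolide that fixes the C9=C10 geometry and releases the 19-OH on opening.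
- The C25 salt comes from an ε-C15 phosphonium salt (from α-ionone via C3 oxidation/reduction, lipase resolution, vinyl Grignard, PPh3·HBr) plus the C10-dialdehyde; the C15 lactol comes from actinol enol triflate, TMS-acetylene and 4-bromofuranone by two Sonogashira couplings.
- Rings: both six-membered rings are bought preformed (α-ionone, actinol) and no carbocycle is built; the only ring event is butenolide → lactol → opening in the Wittig step.

Assumption: (4R,6R)-actinol, the C10-dialdehyde and 4-bromofuran-2(5H)-one are bought as catalogue/industrial intermediates; carotenoid numbering (C1–C20, primed for the ε half) is used in the comments.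

**Step 1**
Reactants: 1 (±)-α-ionone
Product: 2 (±)-α-ionone ethylene ketal
Conditions: HOCH2CH2OH, HC(OEt)3, p-TsOH (cat.), rt
Reagents that add atoms: ethylene glycol, OCCO
Why: Acid-catalysed ketalisation (orthoformate takes up the water) masks the side-chain C9 carbonyl so that the ring carbonyl introduced next can be reduced on its own; the racemic C6 centre is untouched.

**Step 2**
Reactants: 2 (±)-α-ionone ethylene ketal
Product: 3 (±)-3-oxo-α-ionone ethylene ketal
Conditions: t-BuOOH (70% aq, 5 equiv), Rh2(cap)4 (1 mol%), K2CO3 (0.5 equiv), CH2Cl2, rt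
Reagents that add atoms: tert-butyl hydroperoxide, CC(C)(C)OO
Why: Dirhodium caprolactamate/TBHP allylic C–H oxidation goes to the only unhindered ring allylic CH2 (C3) and stops at the conjugated enone, the known outcome for α-ionone-type rings.

**Step 3**
Reactants: 3 (±)-3-oxo-α-ionone ethylene ketal
Product: 5 rac-trans-(3R*,6R*)-3-hydroxy-α-ionone, via hydroxy ketal 4 (not isolated)
Conditions: NaBH4, CeCl3·7H2O, MeOH, −20 °C; then PPTS, acetone–H2O, 40 °C; SiO2 (cis isomer removed)
Reagents that add atoms: water, O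
Why: Luche 1,2-reduction creates the C3 carbinol with only modest substrate control and PPTS hydrolysis frees the C9 ketone, so the trans (3R*,6R*) racemate is obtained after chromatographic removal of the cis isomer.

**Step 4**
Reactants: 5 rac-trans-(3R*,6R*)-3-hydroxy-α-ionone
Product: 6 (3R,6R)-3-hydroxy-α-ionone
Conditions: lipase PS (Burkholderia cepacia, immobilised), vinyl acetate, MTBE, 30 °C, to ca. 55% conversion; SiO2 (alcohol separated from the (3S,6S)-acetate)
Reagents that add atoms: none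
Why: Lipase kinetic resolution (Kazlauskas rule): the enzyme is expected to acetylate the (3S)-carbinol, the spatial analogue of the fast-reacting (3R)-alcohol in the 3-hydroxy-β-ionone series, so unreacted (3R,6R)-alcohol is recovered in high ee, which fixes the absolute configuration of C3′ and C6′.

**Step 5**
Reactants: 6 (3R,6R)-3-hydroxy-α-ionone
Product: 7 (1R,4R)-4-[(1E)-3-hydroxy-3-methylpenta-1,4-dien-1-yl]-3,5,5-trimethylcyclohex-2-en-1-ol
Conditions: CH2=CHMgBr (2.5 equiv), THF, −20 → 0 °C; aq. NH4Cl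
Reagents that add atoms: vinylmagnesium bromide, C=C[Mg]Br
Why: 1,2-Grignard addition to the methyl enone after deprotonation of the free OH; the new tertiary carbinol centre forms as a mixture and is erased in step 6.

**Step 6**
Reactants: 7 (1R,4R)-4-[(1E)-3-hydroxy-3-methylpenta-1,4-dien-1-yl]-3,5,5-trimethylcyclohex-2-en-1-ol
Product: 8 [(2E,4E)-5-[(1R,4R)-4-hydroxy-2,6,6-trimethylcyclohex-2-en-1-yl]-3-methylpenta-2,4-dien-1-yl]triphenylphosphonium bromide
Conditions: PPh3·HBr (1.05 equiv), MeOH–CH2Cl2, 0 °C → rt; crystallisation (EtOAc)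
Reagents that add atoms: triphenylphosphine hydrobromide, [Br-].[PH+](c1ccccc1)(c1ccccc1)c1ccccc1
Why: Phosphonium salt synthesis with allylic transposition (SN1/SN2′): the tertiary bis-allylic alcohol ionises far faster than the ring allylic alcohol and PPh3 attacks the primary terminus, giving the thermodynamic (E)-trisubstituted C9′=C10′ alkene.

**Step 7**
Reactants: 8 ε-C15 phosphonium bromide; 9 (2E,4E,6E)-2,7-dimethylocta-2,4,6-trienedial (C10-dialdehyde, 3 equiv)
Product: 10 (2E,4E,6E,8E,10E,12E)-13-[(1R,4R)-4-hydroxy-2,6,6-trimethylcyclohex-2-en-1-yl]-2,7,11-trimethyltrideca-2,4,6,8,10,12-hexaenal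
Conditions: NaOMe (1.1 equiv), CH2Cl2–MeOH, −10 °C → rt; then heptane, 80 °C (Z→E); SiO2
Reagents that add atoms: none
Why: Wittig mono-olefination of the symmetrical dialdehyde used in excess forms C11′=C12′, and the E/Z mixture converges on the all-E polyenal on thermal equilibration, as in standard C15 + C10 carotenoid assembly.

**Step 8**
Reactants: 10 C25 hydroxy-aldehyde
Product: 12 [(2E,4E,6E,8E,10E,12E)-13-[(1R,4R)-4-hydroxy-2,6,6-trimethylcyclohex-2-en-1-yl]-2,7,11-trimethyltrideca-2,4,6,8,10,12-hexaen-1-yl]triphenylphosphonium bromide, via C25 alcohol 11 (not isolated)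
Conditions: NaBH4, EtOH–CH2Cl2, 0 °C; AcOH quench; then PPh3·HBr, MeOH, 0 °C → rt, dark
Reagents that add atoms: triphenylphosphine hydrobromide, [Br-].[PH+](c1ccccc1)(c1ccccc1)c1ccccc1
Why: Chemoselective 1,2-reduction of the polyenal followed by the retinol-type conversion of a polyenylic primary alcohol into its triphenylphosphonium salt (delocalised cation captured by PPh3 at the terminus); the less ionisable ring allylic OH survives at 0 °C.

**Step 9**
Reactants: 13 (4R,6R)-4-hydroxy-2,2,6-trimethylcyclohexanone (actinol)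
Product: 14 (4R,6R)-4-[(tert-butyldimethylsilyl)oxy]-2,2,6-trimethylcyclohexanone
Conditions: TBSCl, imidazole, DMF, rt
Reagents that add atoms: tert-butyldimethylsilyl chloride, CC(C)(C)[Si](C)(C)Cl
Why: Standard silylation of the secondary alcohol so that only the ketone is deprotonated in step 10; both stereocentres are untouched.

**Step 10**
Reactants: 14 TBS-protected actinol
Product: 15 (4R)-4-[(tert-butyldimethylsilyl)oxy]-2,6,6-trimethylcyclohex-1-en-1-yl trifluoromethanesulfonate
Conditions: KHMDS, THF, −78 °C; then PhNTf2, −78 → 0 °C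
Reagents that add atoms: N-phenylbis(trifluoromethanesulfonimide), O=S(=O)(N(c1ccccc1)S(=O)(=O)C(F)(F)F)C(F)(F)F
Why: The ketone has a single enolisable position (C6–H), so enolate O-triflation gives one tetrasubstituted enol triflate; the C6 centre is erased and the carbinol centre (future C3, R) is unaffected.

**Step 11**
Reactants: 15 enol triflate
Product: 17 (1R)-4-ethynyl-3,5,5-trimethylcyclohex-3-en-1-ol, via silylated enyne 16 (not isolated)
Conditions: Me3SiC≡CH, Pd(PPh3)4 (5 mol%), CuI (10 mol%), Et3N, DMF, 50 °C; then TBAF (3 equiv), THF, 0 °C → rt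
Reagents that add atoms: ethynyltrimethylsilane, C#C[Si](C)(C)C
Why: Sonogashira coupling of the hindered cyclohexenyl triflate (well precedented for 2,6,6-trimethylcyclohexenyl triflates) followed by fluoride removal of both the C–SiMe3 and O–TBS groups in the same pot.

**Step 12**
Reactants: 17 (1R)-4-ethynyl-3,5,5-trimethylcyclohex-3-en-1-ol; 18 4-bromofuran-2(5H)-one
Product: 19 4-{[(4R)-4-hydroxy-2,6,6-trimethylcyclohex-1-en-1-yl]ethynyl}furan-2(5H)-one
Conditions: PdCl2(PPh3)2 (3 mol%), CuI (6 mol%), i-Pr2NEt, THF, rt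
Reagents that add atoms: none
Why: Sonogashira coupling at the activated β-bromobutenolide; the lactone ring holds the future C19 oxygen and C11 cis on the C9=C10 bond, i.e. C8 trans to C11 as in the target.

**Step 13**
Reactants: 19 alkynyl butenolide
Product: 20 4-{[(4R)-4-hydroxy-2,6,6-trimethylcyclohex-1-en-1-yl]ethynyl}-2,5-dihydrofuran-2-ol
Conditions: DIBAL-H (2.2 equiv), CH2Cl2, −78 °C; Rochelle salt; used at once
Reagents that add atoms: none
Why: DIBAL half-reduction of the lactone at −78 °C (stable aluminium hemiacetal) gives the lactol; the anomeric centre is irrelevant because it becomes C11 of the polyene.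

**Step 14**
Reactants: 20 C15 lactol; 12 C25 phosphonium bromide
Product: 21 (3R,3′R,6′R)-7,8-didehydro-β,ε-carotene-3,19,3′-triol
Conditions: NaOMe (2.5 equiv), CH2Cl2–MeOH, 0 °C → rt, dark, Ar; then EtOAc, 50 °C, 1 h (11Z→11E); SiO2, crystallisation at −20 °C
Reagents that add atoms: none
Why: Wittig olefination through the ring-opened (Z)-γ-hydroxy-enal tautomer of the lactol forms C11=C12 and releases the 19-OH as the only primary alcohol; the C9=C10 geometry is inherited from the butenolide, and the hindered 11Z isomer is equilibrated to 11E under mild heat that leaves the C9 geometry alone.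

**Step 15**
Reactants: 21 C40 triol; 22 (E)-oct-2-enoic acid (1.05 equiv)
Product: 23 (3R,3′R,6′R)-3,3′-dihydroxy-7,8-didehydro-β,ε-caroten-19-yl (2E)-oct-2-enoate
Conditions: EDC·HCl (1.2 equiv), DMAP (5 mol%), CH2Cl2, −20 °C, dark
Reagents that add atoms: none
Why: Steglich esterification with a slight excess of acid at low temperature acylates the unhindered primary allylic 19-OH much faster than the two ring secondary alcohols, forming the C19–O ester bond.

**Step 16**
Reactants: 23 7,8-didehydro 19-octenoate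
Product: 24 (3R,3′R,6′R)-3,3′-dihydroxy-8-oxo-7,8-dihydro-β,ε-caroten-19-yl (2E)-oct-2-enoate (target)
Conditions: IPrAuNTf2 (3 mol%), H2O (10 equiv), 1,4-dioxane, 25 °C, dark, Ar
Reagents that add atoms: water, O
Why: Proposed new method: cationic NHC–gold(I) activates the C7≡C8 triple bond, the carbonyl oxygen of the neighbouring 19-octenoate adds 6-exo-dig at C8 (the alkyne carbon whose positive charge the polyene also stabilises) to give a six-membered acyloxonium (1,3-dioxinylium) vinyl-gold species, water attacks the acyloxonium carbon, collapse returns the ester to O19 and frees the C8 enol, and protodeauration/tautomerisation give C7H2–C8=O with no new stereocentre; the closest known reaction type is the gold-catalysed neighbouring-ester-assisted hydration of propargylic acetates to α-acyloxy ketones (5-exo), which has not been shown with a six-membered acyloxy relay or on a polyene-conjugated 7,8-didehydrocarotenoid.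

**Compound list**
1 | (±)-α-ionone, (E)-4-(2,6,6-trimethylcyclohex-2-en-1-yl)but-3-en-2-one (racemic) | CC(=O)/C=C/C1C(C)=CCCC1(C)C | starting material
2 | (±)-α-ionone ethylene ketal, 2-methyl-2-[(E)-2-(2,6,6-trimethylcyclohex-2-en-1-yl)ethenyl]-1,3-dioxolane (racemic) | CC1(/C=C/C2C(C)=CCCC2(C)C)OCCO1 | intermediate
3 | (±)-3-oxo-α-ionone ethylene ketal, 4-[(E)-2-(2-methyl-1,3-dioxolan-2-yl)ethenyl]-3,5,5-trimethylcyclohex-2-en-1-one (racemic) | CC1(/C=C/C2C(C)=CC(=O)CC2(C)C)OCCO1 | intermediate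
4 | 3-hydroxy-α-ionone ethylene ketal (cis/trans mixture, racemic; not isolated) | CC1(/C=C/C2C(C)=CC(O)CC2(C)C)OCCO1 | intermediate
5 | rac-trans-(3R*,6R*)-3-hydroxy-α-ionone (1:1 pair of enantiomers) | CC(=O)/C=C/[C@H]1C(C)=C[C@H](O)CC1(C)C.CC(=O)/C=C/[C@@H]1C(C)=C[C@@H](O)CC1(C)C | intermediate
6 | (3R,6R)-3-hydroxy-α-ionone, (E)-4-[(1R,4R)-4-hydroxy-2,6,6-trimethylcyclohex-2-en-1-yl]but-3-en-2-one | CC(=O)/C=C/[C@H]1C(C)=C[C@H](O)CC1(C)C | intermediate
7 | (1R,4R)-4-[(1E)-3-hydroxy-3-methylpenta-1,4-dien-1-yl]-3,5,5-trimethylcyclohex-2-en-1-ol (side-chain carbinol epimers) | C=CC(C)(O)/C=C/[C@H]1C(C)=C[C@H](O)CC1(C)C | intermediate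
8 | [(2E,4E)-5-[(1R,4R)-4-hydroxy-2,6,6-trimethylcyclohex-2-en-1-yl]-3-methylpenta-2,4-dien-1-yl]triphenylphosphonium bromide | [Br-].c1ccccc1[P+](c1ccccc1)(c1ccccc1)C/C=C(C)/C=C/[C@H]1C(C)=C[C@H](O)CC1(C)C | intermediate
9 | (2E,4E,6E)-2,7-dimethylocta-2,4,6-trienedial (C10-dialdehyde) | O=C/C(C)=C/C=C/C=C(C)/C=O | starting material
10 | (2E,4E,6E,8E,10E,12E)-13-[(1R,4R)-4-hydroxy-2,6,6-trimethylcyclohex-2-en-1-yl]-2,7,11-trimethyltrideca-2,4,6,8,10,12-hexaenal | O=C/C(C)=C/C=C/C=C(C)/C=C/C=C(C)/C=C/[C@H]1C(C)=C[C@H](O)CC1(C)C | intermediate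
11 | (2E,4E,6E,8E,10E,12E)-13-[(1R,4R)-4-hydroxy-2,6,6-trimethylcyclohex-2-en-1-yl]-2,7,11-trimethyltrideca-2,4,6,8,10,12-hexaen-1-ol (not isolated) | OC/C(C)=C/C=C/C=C(C)/C=C/C=C(C)/C=C/[C@H]1C(C)=C[C@H](O)CC1(C)C | intermediate
12 | [(2E,4E,6E,8E,10E,12E)-13-[(1R,4R)-4-hydroxy-2,6,6-trimethylcyclohex-2-en-1-yl]-2,7,11-trimethyltrideca-2,4,6,8,10,12-hexaen-1-yl]triphenylphosphonium bromide | [Br-].c1ccccc1[P+](c1ccccc1)(c1ccccc1)C/C(C)=C/C=C/C=C(C)/C=C/C=C(C)/C=C/[C@H]1C(C)=C[C@H](O)CC1(C)C | intermediate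
13 | (4R,6R)-4-hydroxy-2,2,6-trimethylcyclohexanone (actinol) | O=C1[C@H](C)C[C@@H](O)CC1(C)C | starting material
14 | (4R,6R)-4-[(tert-butyldimethylsilyl)oxy]-2,2,6-trimethylcyclohexanone | O=C1[C@H](C)C[C@@H](O[Si](C)(C)C(C)(C)C)CC1(C)C | intermediate
15 | (4R)-4-[(tert-butyldimethylsilyl)oxy]-2,6,6-trimethylcyclohex-1-en-1-yl trifluoromethanesulfonate | FC(F)(F)S(=O)(=O)OC1=C(C)C[C@@H](O[Si](C)(C)C(C)(C)C)CC1(C)C | intermediate
16 | tert-butyldimethyl{[(1R)-3,5,5-trimethyl-4-[(trimethylsilyl)ethynyl]cyclohex-3-en-1-yl]oxy}silane (not isolated) | C[Si](C)(C)C#CC1=C(C)C[C@@H](O[Si](C)(C)C(C)(C)C)CC1(C)C | intermediate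
17 | (1R)-4-ethynyl-3,5,5-trimethylcyclohex-3-en-1-ol | C#CC1=C(C)C[C@@H](O)CC1(C)C | intermediate
18 | 4-bromofuran-2(5H)-one | O=C1C=C(Br)CO1 | starting material
19 | 4-{[(4R)-4-hydroxy-2,6,6-trimethylcyclohex-1-en-1-yl]ethynyl}furan-2(5H)-one | O=C1C=C(C#CC2=C(C)C[C@@H](O)CC2(C)C)CO1 | intermediate
20 | 4-{[(4R)-4-hydroxy-2,6,6-trimethylcyclohex-1-en-1-yl]ethynyl}-2,5-dihydrofuran-2-ol (both anomers) | OC1OCC(C#CC2=C(C)C[C@@H](O)CC2(C)C)=C1 | intermediate
21 | (3R,3′R,6′R)-7,8-didehydro-β,ε-carotene-3,19,3′-triol (C19 cis to C11 on C9=C10; all other chain double bonds E) | OC\C(=C/C=C/C(C)=C/C=C/C=C(C)/C=C/C=C(C)/C=C/[C@H]1C(C)=C[C@H](O)CC1(C)C)C#CC1=C(C)C[C@@H](O)CC1(C)C | intermediate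
22 | (E)-oct-2-enoic acid | CCCCC/C=C/C(=O)O | starting material
23 | (3R,3′R,6′R)-3,3′-dihydroxy-7,8-didehydro-β,ε-caroten-19-yl (2E)-oct-2-enoate | CCCCC/C=C/C(=O)OC\C(=C/C=C/C(C)=C/C=C/C=C(C)/C=C/C=C(C)/C=C/[C@H]1C(C)=C[C@H](O)CC1(C)C)C#CC1=C(C)C[C@@H](O)CC1(C)C | intermediate
24 | (3R,3′R,6′R)-3,3′-dihydroxy-8-oxo-7,8-dihydro-β,ε-caroten-19-yl (2E)-oct-2-enoate | CCCCC/C=C/C(=O)OC\C(=C/C=C/C(C)=C/C=C/C=C(C)/C=C/C=C(C)/C=C/[C@H]1C(C)=C[C@H](O)CC1(C)C)C(=O)CC1=C(C)C[C@@H](O)CC1(C)C | target

**Totals**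
Total step count: 16. Longest linear sequence: 11 steps (steps 1–8, then 14–16); the actinol branch is steps 9–13.

**Three steps most likely to fail**

Step 16 (proposed gold hydration; the polyene may bind the catalyst or isomerise). The fallback sets out from 21 and comes back at 24, replacing π-acid hydration by known hydroxyl-tethered hydrosilylation and oxidation of a homopropargylic-type alcohol. Compound 21 is silylated with 1,1,3,3-tetramethyldisilazane to the tris(dimethylsilyl) ether F1. Platinum(0) (Karstedt) catalysis then effects intramolecular syn-hydrosilylation from the 19-O–SiMe2H group (5-exo-dig, Si to C8, H to C7), giving the cyclic vinylsilane F2. Tamao–Fleming oxidation (KF, KHCO3, H2O2, THF–MeOH) converts C8–Si into the C8 enol and hence the ketone while cleaving all Si–O bonds, giving siphonaxanthin F3. F3 is acylated at its primary 19-OH with 22 under the step 15 conditions to give 24.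

Step 14 (Wittig on the lactol; the 2,5-dihydrofuran-2-ol can dehydrate to a furan or lose its Z geometry before olefination). The fallback sets out from 19 and comes back at 21, using an open-chain, silyl-protected aldehyde instead of the lactol. Butenolide 19 is opened with MeNH(OMe)·HCl/Me3Al and the resulting alkoxides are trapped in the same pot with TESOTf/2,6-lutidine to give the bis-triethylsilyl Weinreb amide F4. DIBAL-H at −78 °C gives the (Z)-silyloxy enal F5, which cannot cyclise. Wittig reaction with 12 (NaOMe, CH2Cl2–MeOH) gives the 3,19-bis-triethylsilyl ether F6, and HF·pyridine in THF at 0 °C returns 21.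

Step 15 (selective acylation of the primary 19-OH in the presence of two secondary OH groups). The fallback sets out from 21 and comes back at 23 by Mitsunobu esterification (PPh3, DIAD, 22, THF, −20 °C). Here the alcohol rather than the acid is activated; the oxyphosphonium forms much faster at the primary carbinol and the carboxylate displaces it at C19, so no acyl-transfer selectivity is needed. No new compound is made.

**Further compounds**
F1 | step 16 | (3R,3′R,6′R)-3,19,3′-tris[(dimethylsilyl)oxy]-7,8-didehydro-β,ε-carotene | C[SiH](C)OC\C(=C/C=C/C(C)=C/C=C/C=C(C)/C=C/C=C(C)/C=C/[C@H]1C(C)=C[C@H](O[SiH](C)C)CC1(C)C)C#CC1=C(C)C[C@@H](O[SiH](C)C)CC1(C)C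
F2 | step 16 | cyclic vinylsilane (19-O–SiMe2–C8 oxasilolane with exocyclic C7=C8; 3,3′-bis(dimethylsilyl) ether) | C[Si]1(C)OC\C(=C/C=C/C(C)=C/C=C/C=C(C)/C=C/C=C(C)/C=C/[C@H]2C(C)=C[C@H](O[SiH](C)C)CC2(C)C)\C1=C/C1=C(C)C[C@@H](O[SiH](C)C)CC1(C)C
F3 | step 16 | siphonaxanthin, (3R,3′R,6′R)-3,19,3′-trihydroxy-7,8-dihydro-β,ε-caroten-8-one | OC\C(=C/C=C/C(C)=C/C=C/C=C(C)/C=C/C=C(C)/C=C/[C@H]1C(C)=C[C@H](O)CC1(C)C)C(=O)CC1=C(C)C[C@@H](O)CC1(C)C
F4 | step 14 | (2Z)-N-methoxy-N-methyl-4-[(triethylsilyl)oxy]-3-{[(4R)-2,6,6-trimethyl-4-[(triethylsilyl)oxy]cyclohex-1-en-1-yl]ethynyl}but-2-enamide | CON(C)C(=O)/C=C(\CO[Si](CC)(CC)CC)C#CC1=C(C)C[C@@H](O[Si](CC)(CC)CC)CC1(C)C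
F5 | step 14 | (2Z)-4-[(triethylsilyl)oxy]-3-{[(4R)-2,6,6-trimethyl-4-[(triethylsilyl)oxy]cyclohex-1-en-1-yl]ethynyl}but-2-enal | O=C/C=C(\CO[Si](CC)(CC)CC)C#CC1=C(C)C[C@@H](O[Si](CC)(CC)CC)CC1(C)C
F6 | step 14 | (3R,3′R,6′R)-3,19-bis[(triethylsilyl)oxy]-7,8-didehydro-β,ε-caroten-3′-ol | CC[Si](CC)(CC)OC\C(=C/C=C/C(C)=C/C=C/C=C(C)/C=C/C=C(C)/C=C/[C@H]1C(C)=C[C@H](O)CC1(C)C)C#CC1=C(C)C[C@@H](O[Si](CC)(CC)CC)CC1(C)C
F0 | step 15 | none | none
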